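**Remark on the chemistry (assumption).** The target has a mirror plane through O1 and the midpoint of C3–C4, so it is the achiral meso (2R,3S,4R,5S) isomer. A single-enantiomer butenolide is therefore neither produced by this achiral assembly nor needed: every chiral intermediate is carried as the racemate, and its SMILES shows one enantiomer only to fix the relative configuration. The carbinol carbon made in step 4 is written without a descriptor, because both epimers converge in step 8.

## Structural features

The target is a 7,7'-epoxylignan-type molecule: one oxolane ring (O1, C2–C5) with a 3,4-dihydroxyphenyl ring on C2 and on C5 and an acetoxymethyl arm on C3 and on C4. All four ring carbons are contiguous stereocentres with 2,3-trans, 3,4-cis and 4,5-trans relationships, the two aryl groups being cis to each other. The fragile groups are the two catechols (air oxidation), the two primary acetates (hydride, base, acyl migration) and the two ring C–O bonds, which are benzylic to 4-oxygenated arenes and so ionise under acid and can be hydrogenolysed. That same lability lets C2 and C5 be set by equilibration, each aryl ending trans to its neighbour, whereas C3 and C4 cannot be corrected once they are at the alcohol oxidation level. The real difficulty is therefore the cis pair C3/C4, which carries two identical one-carbon arms and must be made without a ring that enforces it. The key step uses the fact that C5 (aryl and oxygen), C4, C3 and the arm carbon of C3 at the carboxyl level are the four carbons of a γ-aryl butenolide: its only stereocentre, C5, can direct a nucleophile trans onto C4, and the new C4 substituent can direct an electrophile trans onto C3. Trans on the lactone becomes cis on the tetrahydrofuran, because the lactone carbonyl ends as the exocyclic arm of C3 while the exocyclic carbinol carbon ends as ring carbon C2. Both aryl-bearing carbons, C2 and C5, come from one aromatic aldehyde used twice.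

## Logic of the disconnections

15 to 14: the four phenolic O–H bonds are replaced by O–benzyl bonds. Free catechols would not survive the organometallic, oxidative and acidic steps. The gain is a robust, neutral precursor. The demand is a last step that removes four benzyl groups without touching two acetates or the two ring benzylic C–O bonds.

14 to 13: the O1–C2 bond (equivalently O1–C5) is cut. Both ring C–O bonds are benzylic to 4-oxygenated arenes, so they can be formed and re-opened by ionisation. The gain is that the ring disappears and C2 and C5 stop being stereochemical problems. The demand is a closure under thermodynamic control in which the primary oxygens are already capped and the cation does not attack the other arene.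

13 to 12: the two acetyl C–O bonds are cut. Acetates cannot pass the hydride step, and placing them before ring closure also blocks the primary hydroxyls as competing nucleophiles. The demand is discrimination between primary and secondary benzylic hydroxyls.

12 to 11: the two C–H bonds of the C3 arm are removed and the C5–O–C(=O) bond is rejoined. The resulting lactone holds the substituents at C3, C4 and C5 in a defined relation. The demand is a hydride reduction that is faster than retro-aldol cleavage.

11 to 10: the C–O bond of the C4 arm is exchanged for a C–Si bond, since a hydroxymethyl anion cannot be delivered as such. The demand is an oxidation that tolerates a lactone, a free carbinol and electron-rich arenes.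

10 to 6, 8 and 2: the C4–CH2 bond and the C3–carbinol bond are cut. These are the bonds at the β- and α-carbons of an unsaturated lactone, so they form by conjugate addition and aldol trapping in one flask. The gain is three simple components, the second aryl group coming from the same 2 that builds 6. The demand is a trans,trans relay from C5, and conjugate addition that outruns deprotonation at C5.

8 to 7: the C–Mg bond is cut; magnesium insertion into the C–Cl bond restores it.

6 to 4 (through 5): the lactone acyl–O bond is cut and the alkene is traced back to an alkyne. The Z geometry needed for ring closure then comes from cis-semihydrogenation. The demand is that the benzyl ethers are not cleaved.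

4 to 1 and 2: the bond between the carbinol carbon and the alkyne is cut. An acetylide adds to a non-enolisable aldehyde; the demand is a low temperature for the unstable anion derived from 1.

## Other disconnections considered

Alternative 1: The cut runs through C3–C4 and O1–C5, so C2/C3 come from an aroylacetate and C4/C5 from a cinnamyl unit, joined as the ester A1.
- Forward key step: Mn(OAc)3 (trivalent manganese) oxidises the β-keto ester of A1 to a C3 radical, which closes the γ-lactone onto the styrene. Cu(OAc)2 (divalent copper) oxidises the benzylic radical at C5 to a cation, and the enol oxygen of the aryl ketone traps it to give the furo[3,4-c]furanone A2.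
- In favour: two rings and two skeletal bonds arise in one operation. Once C2=C3 is reduced, the cis ring fusion makes C3/C4 cis a geometric necessity. This is a firmer guarantee than two consecutive 1,2-inductions, and here the alternative is the better.
- Against: the tetrasubstituted, push–pull C2=C3 enol ether of A2 still has to be reduced. Hydrogen should arrive on the convex face, leaving the C2 aryl cis to C3, so an acid epimerisation at C2 would have to follow. The radical closure of an allylic ester is slowed by the ester conformation. Four silyl-protected phenols on electron-rich rings must survive a one-electron oxidant in hot acetic acid. Fluoride removal of the silyl groups at the end would expose the acetates to phenoxides.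
- Comparison: on structure the alternative fixes C3/C4 better; on mechanism the chosen plan uses polar steps with a predictable facial bias, while the oxidant tolerance of the arenes is the open question for A1. On step economy the two are about equal (ester assembly, annulation, alkene reduction, epimerisation, lactone reduction, acetylation, desilylation against nine steps).

Alternative 2: The cut is C2–C3. The α-diazo lactone A3 already holds C4 and C5 and carries the second aryl group as a benzylic ether on the C5 oxygen.
- Forward key step: A3 loses N2 under Rh2(O2CCPh3)4, and the rhodium carbene at C3 inserts into the benzylic C–H bond of that ether (1,5-insertion). This closes the tetrahydrofuran cis-fused to the lactone and gives A4.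
- In favour: after the key step all four stereocentres sit in a rigid bicycle, C3/C4 cis by ring fusion and both aryl groups exo. The end-game is only lactone reduction, acetylation of a diol with no other hydroxyl, and hydrogenolysis. The selective acetylation and the acid-mediated closure of the chosen plan are avoided; on these points the alternative is the better.
- Against: A3 is costly to reach. The anti C4/C5 relationship must be set beforehand, a hindered benzylic oxygen must be alkylated with an electron-rich benzyl halide, and diazo transfer to a lactone needs prior α-activation. The carbene has the C4–H beside it (1,2-hydride shift to a butenolide, which the bulky triphenylacetate ligands are meant to suppress). It must also choose the intended C–H over the four O–CH2Ph groups and over addition to four electron-rich arenes. An energetic diazo intermediate is a safety cost the chosen plan does not carry.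
- Comparison: on structure the two are equal for C2 and C5 (kinetic exo selectivity there, thermodynamic selection here) and the alternative is better for C3/C4. On step economy it is longer, about eleven steps or more against nine.

Alternative 3: Both C–aryl bonds are cut. The ring comes from the exo-oxanorbornene diacetate A5 by oxidative cleavage of its alkene to the cis-diacid A6.
- Forward key step: A6 couples twice with the aryl bromide A7 under [Ir(dF(CF3)ppy)2(dtbbpy)]PF6 and NiCl2(dme)/4,4'-di-tert-butyl-2,2'-bipyridine with visible light. Each carboxylate is oxidised by the excited iridium complex and loses CO2 to an α-oxy radical at C2 or C5, which nickel joins to the aryl group. The product A8 is the same compound as 14.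
- In favour: it is the shortest plan, about six steps from bulk chemicals, so it is better on step economy. Every intermediate is meso, and the C3/C4 cis pair comes from a cycloaddition and is never at risk, which is also better. Capture of each radical anti to the adjacent acetoxymethyl group should give the trans relationship.
- Against: two consecutive sp3–sp2 couplings must both succeed on one molecule with an electron-rich aryl bromide, the least willing class in oxidative addition to nickel. Protodecarboxylation and the mono-arylated acid are obvious competitors. After the first coupling the substrate carries a doubly activated benzylic ether C–H under photoredox conditions.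
- Comparison: selection at C2 and C5 is kinetic, but a wrong isomer could be corrected by the same acid equilibration the chosen plan uses, so the plans are equal there. Both end with the same hydrogenolysis. The chosen plan is longer, but each of its bonds is formed by a polar reaction of established scope.

Key step: step 4

## Route

Step 1
Reactants: 1 ethyl propiolate; 2 3,4-bis(benzyloxy)benzaldehyde
Product: 4 ethyl 4-[3,4-bis(benzyloxy)phenyl]-4-hydroxybut-2-ynoate (racemic), via lithium ethyl propiolate 3 (not isolated)
Conditions: LiN(SiMe3)2, THF, −78 °C; then 2, −78 °C; aq NH4Cl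
Reagents that add atoms: none
Why: The amide base deprotonates the ester-activated terminal alkyne at −78 °C, and acetylide 3 adds 1,2 to the non-enolisable aldehyde (acetylide addition to a carbonyl); the low temperature keeps 3 from self-condensing. The carbinol centre forms racemic, which is all the meso target needs.

Step 2
Reactants: 4 ethyl 4-[3,4-bis(benzyloxy)phenyl]-4-hydroxybut-2-ynoate
Product: 6 5-[3,4-bis(benzyloxy)phenyl]furan-2(5H)-one (racemic), via Z-hydroxy enoate 5 (not isolated)
Conditions: H2 (1 atm), Pd/CaCO3 poisoned with Pb(OAc)2, quinoline, EtOAc, rt; filter; then PPTS (cat.), CH2Cl2, rt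
Reagents that add atoms: none
Why: Syn delivery of hydrogen on the poisoned palladium surface (cis-semihydrogenation of an alkyne) gives the Z-enoate 5, whose hydroxyl lies next to the ester and lactonises under mild acid with loss of ethanol. Aryl benzyl ethers are not cleaved on this catalyst, and no stereocentre is made or touched.

Step 3
Reactants: 7 (chloromethyl)isopropoxydimethylsilane
Product: 8 (isopropoxydimethylsilyl)methylmagnesium chloride (titrated THF solution, used directly)
Conditions: Mg turnings, BrCH2CH2Br (cat.), THF, rt → 45 °C
Reagents that add atoms: magnesium, [Mg]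
Why: Magnesium inserts into the C–Cl bond (Grignard formation); the hindered isopropoxy group keeps the Si–O bond intact beside its own carbanion, which is the standard way to make this hydroxymethyl anion equivalent.

Step 4
Reactants: 6 5-[3,4-bis(benzyloxy)phenyl]furan-2(5H)-one; 8 (isopropoxydimethylsilyl)methylmagnesium chloride; 2 3,4-bis(benzyloxy)benzaldehyde
Product: 10 rac-(3R,4S,5S)-5-[3,4-bis(benzyloxy)phenyl]-3-{[3,4-bis(benzyloxy)phenyl](hydroxy)methyl}-4-[(isopropoxydimethylsilyl)methyl]oxolan-2-one (carbinol epimers), via chloromagnesium enolate 9 (not isolated)
Conditions: CuI (10 mol%), 8 (1.2 equiv), THF, −78 °C, slow addition of 6; then 2 (1.5 equiv), −78 → −40 °C; aq NH4Cl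
Reagents that add atoms: none
Why: Transmetalation of 8 to CuI gives a silylmethyl cuprate that binds the C3=C4 bond of 6, adds oxidatively at C4 to a trivalent copper species and reductively eliminates, forming the C4–CH2 bond and enolate 9 and returning monovalent copper. Enolate 9 then adds to aldehyde 2 through a closed, magnesium-bridged six-membered transition state and forms the C3–carbinol bond; the closest known reaction type is the copper-catalysed Grignard conjugate addition–aldol three-component coupling of cyclic enones and butenolides, here with a silylmethyl Grignard reagent as hydroxymethyl anion equivalent. No ring is formed, so no mode of closure is involved. C4 is controlled by C5: the cuprate approaches the nearly planar butenolide on the face opposite the aryl group (4,5-trans). C3 is controlled by C4: the aldehyde approaches the enolate face opposite the new silylmethyl group (3,4-trans), as in aldol reactions of β-substituted butyrolactone enolates. The carbinol carbon is not controlled and need not be, since it is re-set in step 8. The step needs 1,4-addition to outrun removal of the acidic C5–H and 1,2-addition; copper catalysis at −78 °C, the low basicity of the α-silyl Grignard reagent and slow addition of 6 to the reagent secure this, and 2 is added only after 6 is consumed so that it meets enolate rather than Grignard reagent. Racemic 6 suffices because both enantiomeric series lead to the same meso product.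

Step 5
Reactants: 10 rac-(3R,4S,5S)-5-[3,4-bis(benzyloxy)phenyl]-3-{[3,4-bis(benzyloxy)phenyl](hydroxy)methyl}-4-[(isopropoxydimethylsilyl)methyl]oxolan-2-one
Product: 11 rac-(3R,4R,5S)-5-[3,4-bis(benzyloxy)phenyl]-3-{[3,4-bis(benzyloxy)phenyl](hydroxy)methyl}-4-(hydroxymethyl)oxolan-2-one (carbinol epimers)
Conditions: 30% aq H2O2, KF, KHCO3, THF/MeOH, rt
Reagents that add atoms: hydrogen peroxide, OO
Why: Tamao–Kumada oxidation: fluoride and bicarbonate raise the alkoxysilane to a hypervalent silicate, hydroperoxide adds, and the CH2 group migrates from silicon to oxygen. The lactone, carbinol and benzyl ethers tolerate the buffered peroxide, and any translactonisation onto the new primary alcohol is harmless because step 6 reduces both lactone isomers to the same tetraol.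

Step 6
Reactants: 11 rac-(3R,4R,5S)-5-[3,4-bis(benzyloxy)phenyl]-3-{[3,4-bis(benzyloxy)phenyl](hydroxy)methyl}-4-(hydroxymethyl)oxolan-2-one
Product: 12 rac-(1S,2R,3S)-1,4-bis[3,4-bis(benzyloxy)phenyl]-2,3-bis(hydroxymethyl)butane-1,4-diol (C4 epimers)
Conditions: LiAlH4, THF, 0 °C → rt; H2O/aq NaOH work-up
Reagents that add atoms: none
Why: Hydride reduction of the γ-lactone (two hydride transfers through the lactol aluminate) gives the C3 hydroxymethyl arm and frees the C5 benzylic hydroxyl; no stereocentre is touched and benzyl ethers are inert. Starting at 0 °C lets reduction outpace retro-aldol cleavage of the β-alkoxide.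

Step 7
Reactants: 12 rac-(1S,2R,3S)-1,4-bis[3,4-bis(benzyloxy)phenyl]-2,3-bis(hydroxymethyl)butane-1,4-diol
Product: 13 rac-(1S,2R,3S)-2,3-bis(acetoxymethyl)-1,4-bis[3,4-bis(benzyloxy)phenyl]butane-1,4-diol (C4 epimers)
Conditions: AcCl (2.2 equiv), 2,4,6-collidine, CH2Cl2, −78 °C
Reagents that add atoms: acetyl chloride, CC(=O)Cl
Why: Nucleophilic acyl substitution under steric discrimination: acetyl chloride with the hindered base collidine at −78 °C acylates the unhindered primary hydroxyls much faster than the flanked secondary benzylic ones (known primary-selective acetylation). This installs the acetates of the target and removes the primary oxygens as nucleophiles for step 8.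

Step 8
Reactants: 13 rac-(1S,2R,3S)-2,3-bis(acetoxymethyl)-1,4-bis[3,4-bis(benzyloxy)phenyl]butane-1,4-diol
Product: 14 meso-(2R,3S,4R,5S)-{2,5-bis[3,4-bis(benzyloxy)phenyl]oxolane-3,4-diyl}bis(methylene) diacetate
Conditions: CSA (cat.), 4 Å MS, CH2Cl2, 0 °C → rt
Reagents that add atoms: none
Why: Acid-catalysed cyclodehydration: loss of water from either benzylic hydroxyl gives a cation stabilised by the para-benzyloxy group, which the other benzylic hydroxyl captures to close the five-membered ring (SN1-type etherification). Because both ring C–O bonds can re-ionise, C2 and C5 equilibrate until each aryl is trans to its acetoxymethyl neighbour, while the non-epimerisable C3/C4 pair from step 4 stays cis; both C2 epimers of 13 therefore give the same meso ring.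

Step 9
Reactants: 14 meso-(2R,3S,4R,5S)-{2,5-bis[3,4-bis(benzyloxy)phenyl]oxolane-3,4-diyl}bis(methylene) diacetate
Product: 15 meso-(2R,3S,4R,5S)-[2,5-bis(3,4-dihydroxyphenyl)oxolane-3,4-diyl]bis(methylene) diacetate (CNP0416169.1)
Conditions: H2 (1 atm), Pd/C, EtOAc, rt; work-up under argon
Reagents that add atoms: none
Why: Heterogeneous hydrogenolysis cleaves the four aryl benzyl ethers in neutral ethyl acetate; the acetates are inert, and the ring benzylic C–O bonds, which are secondary and not acid-activated, should be cleaved far more slowly than ArO–CH2Ph bonds. No stereocentre is affected.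

## Compound list

1 | ethyl propiolate | CCOC(=O)C#C | starting material
2 | 3,4-bis(benzyloxy)benzaldehyde | O=Cc1ccc(OCc2ccccc2)c(OCc2ccccc2)c1 | starting material
3 | lithium ethyl propiolate | [Li]C#CC(=O)OCC | intermediate (not isolated)
4 | ethyl 4-[3,4-bis(benzyloxy)phenyl]-4-hydroxybut-2-ynoate (racemic) | CCOC(=O)C#CC(O)c1ccc(OCc2ccccc2)c(OCc2ccccc2)c1 | intermediate
5 | ethyl (Z)-4-[3,4-bis(benzyloxy)phenyl]-4-hydroxybut-2-enoate (racemic) | CCOC(=O)/C=C\C(O)c1ccc(OCc2ccccc2)c(OCc2ccccc2)c1 | intermediate (not isolated)
6 | 5-[3,4-bis(benzyloxy)phenyl]furan-2(5H)-one (racemic; S enantiomer drawn) | O=C1C=C[C@@H](c2ccc(OCc3ccccc3)c(OCc3ccccc3)c2)O1 | intermediate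
7 | (chloromethyl)isopropoxydimethylsilane | CC(C)O[Si](C)(C)CCl | starting material
8 | (isopropoxydimethylsilyl)methylmagnesium chloride | CC(C)O[Si](C)(C)C[Mg]Cl | intermediate
9 | chloromagnesium enolate of trans-5-[3,4-bis(benzyloxy)phenyl]-4-[(isopropoxydimethylsilyl)methyl]oxolan-2-one (racemic) | Cl[Mg]OC1=C[C@H](C[Si](C)(C)OC(C)C)[C@@H](c2ccc(OCc3ccccc3)c(OCc3ccccc3)c2)O1 | intermediate (not isolated)
10 | rac-(3R,4S,5S)-5-[3,4-bis(benzyloxy)phenyl]-3-{[3,4-bis(benzyloxy)phenyl](hydroxy)methyl}-4-[(isopropoxydimethylsilyl)methyl]oxolan-2-one; 3,4-trans, 4,5-trans; carbinol epimers | O=C1O[C@H](c2ccc(OCc3ccccc3)c(OCc3ccccc3)c2)[C@@H](C[Si](C)(C)OC(C)C)[C@@H]1C(O)c1ccc(OCc2ccccc2)c(OCc2ccccc2)c1 | intermediate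
11 | rac-(3R,4R,5S)-5-[3,4-bis(benzyloxy)phenyl]-3-{[3,4-bis(benzyloxy)phenyl](hydroxy)methyl}-4-(hydroxymethyl)oxolan-2-one; 3,4-trans, 4,5-trans; carbinol epimers | O=C1O[C@H](c2ccc(OCc3ccccc3)c(OCc3ccccc3)c2)[C@@H](CO)[C@@H]1C(O)c1ccc(OCc2ccccc2)c(OCc2ccccc2)c1 | intermediate
12 | rac-(1S,2R,3S)-1,4-bis[3,4-bis(benzyloxy)phenyl]-2,3-bis(hydroxymethyl)butane-1,4-diol; C4 epimers | O[C@H](c1ccc(OCc2ccccc2)c(OCc2ccccc2)c1)[C@@H](CO)[C@@H](CO)C(O)c1ccc(OCc2ccccc2)c(OCc2ccccc2)c1 | intermediate
13 | rac-(1S,2R,3S)-2,3-bis(acetoxymethyl)-1,4-bis[3,4-bis(benzyloxy)phenyl]butane-1,4-diol; C4 epimers | O[C@H](c1ccc(OCc2ccccc2)c(OCc2ccccc2)c1)[C@@H](COC(C)=O)[C@@H](COC(C)=O)C(O)c1ccc(OCc2ccccc2)c(OCc2ccccc2)c1 | intermediate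
14 | meso-(2R,3S,4R,5S)-{2,5-bis[3,4-bis(benzyloxy)phenyl]oxolane-3,4-diyl}bis(methylene) diacetate | CC(=O)OC[C@@H]1[C@H](COC(C)=O)[C@@H](c2ccc(OCc3ccccc3)c(OCc3ccccc3)c2)O[C@H]1c1ccc(OCc2ccccc2)c(OCc2ccccc2)c1 | intermediate
15 | meso-(2R,3S,4R,5S)-[2,5-bis(3,4-dihydroxyphenyl)oxolane-3,4-diyl]bis(methylene) diacetate | CC(=O)OC[C@@H]1[C@H](COC(C)=O)[C@@H](c2ccc(O)c(O)c2)O[C@H]1c1ccc(O)c(O)c1 | target

## Step count and least certain steps

Total step count: 9. Longest linear sequence: 8 steps (steps 1, 2, 4, 5, 6, 7, 8, 9); step 3 is a one-step side branch that prepares the Grignard reagent.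

**Step 4 (key step).**
- What may go wrong: removal of the C5 proton of 6 (benzylic, allylic and next to oxygen) by the Grignard reagent or by enolate 9, followed by Michael oligomerisation, may consume the substrate before conjugate addition. Transfer of the α-silyl alkyl group from copper may be slow. The aldol may reverse on warming or show weak facial selectivity at C3.
- Fallback: the two bond formations are separated. Setting out from 6, the CuI-catalysed addition of 8 is run in the presence of Me3SiCl, which accelerates 1,4-addition and traps the enolate as the trimethylsilyl ketene acetal F1. Aqueous work-up hydrolyses F1 to the trans-4-(silylmethyl)-5-aryl lactone F2. Deprotonation of F2 with LiN(iPr)2 in THF at −78 °C and addition of 2 then gives the trans aldol, coming back to the route at 10.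

**Step 8.**
- What may go wrong: the benzylic cation may alkylate the second electron-rich ring irreversibly (Friedel–Crafts closure to an aryltetralin). A neighbouring acetate carbonyl may take part and cause acyl migration and closure through a primary oxygen. Equilibration of C2 and C5 may be incomplete.
- Fallback: the order of the last two operations is inverted so that the ring closes through a neutral para-quinone methide and not a cation. Setting out from 13, hydrogenolysis (H2, Pd/C, EtOAc) gives the tetraphenol diol diacetate F3. Warming F3 in aqueous MeCN with a trace of AcOH should expel water from a 4-hydroxybenzylic position and let the other benzylic hydroxyl add to the quinone methide. The route is rejoined at 15, without 14.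

**Step 7.**
- What may go wrong: chemoselectivity may be poor, with over-acylation at the benzylic hydroxyls or incomplete acylation of the primary ones, and acyl migration may occur on work-up.
- Fallback: acetylation is postponed until the benzylic hydroxyls are gone. Setting out from 12, TBSCl/imidazole in DMF at 0 °C should silylate only the primary hydroxyls to give the bis-silyl ether diol F4. Closure of F4 with CSA (cat.) in CH2Cl2 gives the bis-silyl tetrahydrofuran F5. Bu4NF in THF gives the tetrahydrofuran diol F6, whose only hydroxyls are primary. Ac2O/pyridine then returns to the route at 14.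

**Step 9.**
- What may go wrong: over-reduction, that is hydrogenolysis of a ring benzylic C–O bond after or alongside debenzylation, or incomplete removal of the fourth benzyl group.
- Fallback: a non-reductive dealkylation. Setting out from 14, BCl3 with pentamethylbenzene as cation scavenger in CH2Cl2 at −78 °C, then a methanol quench, cleaves the aryl benzyl ethers and leaves the acetates, coming back at 15. No compound outside the list is made, hence the entry F0.

## Further compounds

F1 | step 4 | trans-{[5-[3,4-bis(benzyloxy)phenyl]-4-[(isopropoxydimethylsilyl)methyl]-4,5-dihydrofuran-2-yl]oxy}trimethylsilane (racemic) | C[Si](C)(C)OC1=C[C@H](C[Si](C)(C)OC(C)C)[C@@H](c2ccc(OCc3ccccc3)c(OCc3ccccc3)c2)O1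
F2 | step 4 | trans-5-[3,4-bis(benzyloxy)phenyl]-4-[(isopropoxydimethylsilyl)methyl]oxolan-2-one (racemic) | O=C1O[C@H](c2ccc(OCc3ccccc3)c(OCc3ccccc3)c2)[C@@H](C[Si](C)(C)OC(C)C)C1
F3 | step 8 | rac-(1S,2R,3S)-2,3-bis(acetoxymethyl)-1,4-bis(3,4-dihydroxyphenyl)butane-1,4-diol (C4 epimers) | O[C@H](c1ccc(O)c(O)c1)[C@@H](COC(C)=O)[C@@H](COC(C)=O)C(O)c1ccc(O)c(O)c1
F4 | step 7 | rac-(1S,2R,3S)-1,4-bis[3,4-bis(benzyloxy)phenyl]-2,3-bis{[(tert-butyldimethylsilyl)oxy]methyl}butane-1,4-diol (C4 epimers) | O[C@H](c1ccc(OCc2ccccc2)c(OCc2ccccc2)c1)[C@@H](CO[Si](C)(C)C(C)(C)C)[C@@H](CO[Si](C)(C)C(C)(C)C)C(O)c1ccc(OCc2ccccc2)c(OCc2ccccc2)c1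
F5 | step 7 | meso-(2R,3S,4R,5S)-2,5-bis[3,4-bis(benzyloxy)phenyl]-3,4-bis{[(tert-butyldimethylsilyl)oxy]methyl}oxolane | CC(C)(C)[Si](C)(C)OC[C@@H]1[C@H](CO[Si](C)(C)C(C)(C)C)[C@@H](c2ccc(OCc3ccccc3)c(OCc3ccccc3)c2)O[C@H]1c1ccc(OCc2ccccc2)c(OCc2ccccc2)c1
F6 | step 7 | meso-(2R,3S,4R,5S)-{2,5-bis[3,4-bis(benzyloxy)phenyl]oxolane-3,4-diyl}dimethanol | OC[C@@H]1[C@H](CO)[C@@H](c2ccc(OCc3ccccc3)c(OCc3ccccc3)c2)O[C@H]1c1ccc(OCc2ccccc2)c(OCc2ccccc2)c1
F0 | step 9 | none | none
A1 | alternative 1 | (E)-3-[3,4-bis(tert-butyldimethylsilyloxy)phenyl]prop-2-en-1-yl 3-[3,4-bis(tert-butyldimethylsilyloxy)phenyl]-3-oxopropanoate | O=C(CC(=O)c1ccc(O[Si](C)(C)C(C)(C)C)c(O[Si](C)(C)C(C)(C)C)c1)OC/C=C/c1ccc(O[Si](C)(C)C(C)(C)C)c(O[Si](C)(C)C(C)(C)C)c1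
A2 | alternative 1 | 4,6-bis[3,4-bis(tert-butyldimethylsilyloxy)phenyl]-dihydrofuro[3,4-c]furan-1-one with C2=C3 enol ether, C5 aryl trans to the lactone CH2 | O=C1OC[C@@H]2[C@@H](c3ccc(O[Si](C)(C)C(C)(C)C)c(O[Si](C)(C)C(C)(C)C)c3)OC(c3ccc(O[Si](C)(C)C(C)(C)C)c(O[Si](C)(C)C(C)(C)C)c3)=C12
A3 | alternative 2 | 3-diazo-4-{[3,4-bis(benzyloxy)phenyl][3,4-bis(benzyloxy)benzyloxy]methyl}oxolan-2-one (anti C4/C5) | [N-]=[N+]=C1C(=O)OC[C@@H]1[C@@H](c1ccc(OCc2ccccc2)c(OCc2ccccc2)c1)OCc1ccc(OCc2ccccc2)c(OCc2ccccc2)c1
A4 | alternative 2 | cis-fused 4,6-bis[3,4-bis(benzyloxy)phenyl]tetrahydrofuro[3,4-c]furan-1-one, both aryl groups exo | O=C2[C@@H]1[C@H](CO2)[C@@H](c3ccc(OCc4ccccc4)c(OCc4ccccc4)c3)O[C@H]1c1ccc(OCc2ccccc2)c(OCc2ccccc2)c1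
A5 | alternative 3 | exo,exo-(7-oxabicyclo[2.2.1]hept-5-ene-2,3-diyl)bis(methylene) diacetate (meso) | CC(=O)OC[C@@H]1[C@H](COC(C)=O)[C@@H](C=C2)O[C@H]12
A6 | alternative 3 | meso-3,4-bis(acetoxymethyl)oxolane-2,5-dicarboxylic acid (carboxyls cis to each other, trans to the arms) | CC(=O)OC[C@@H]1[C@H](COC(C)=O)[C@@H](C(=O)O)O[C@H]1C(=O)O
A7 | alternative 3 | 4-bromo-1,2-bis(benzyloxy)benzene | Brc1ccc(OCc2ccccc2)c(OCc2ccccc2)c1
A8 | alternative 3 | tetra-O-benzyl ether of the target diacetate (identical with 14) | CC(=O)OC[C@@H]1[C@H](COC(C)=O)[C@@H](c2ccc(OCc3ccccc3)c(OCc3ccccc3)c2)O[C@H]1c1ccc(OCc2ccccc2)c(OCc2ccccc2)c1
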